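**Plan**
Retrosynthesis: O-2' is re-benzylated and O-5 re-methylated (21 ⇒ 18). Ring C of 18 is then cut at O1–C8a and C4–C4a in one stroke, giving a β-oxido ester (O1–C2–C3–C4, carrying ring B) and 3,4,5,6-tetramethoxybenzyne. The ester is cut at C2–C3 (acetate aldol).
Enabling feature: C4a and C8a are the only carbons of ring A without oxygen, and they are neighbours. With O-5 carried as OMe, the substituents at C5–C8 are all alike, so ring A is a C2v-symmetric aryne. It accepts nucleophilic O1 and electrophilic C4 in either orientation with the same result.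
Forward: ring A becomes an o-silylaryl triflate (steps 1–3), and the ring-B aldehyde is protected and extended by C3–C4 (steps 4–5). Ring C arises last, in step 6, when the two halves are joined. The new C4=O then singles out the peri O-5 methyl for chelation-controlled removal (step 7), and hydrogenolysis frees O-2' (step 8).
Stereochemistry: the only stereocentre, C2 (S), is set by a catalytic enantioselective Mukaiyama acetate aldol addition to the Si face of the aldehyde (step 5). Its C–O bond becomes C2–O1 and is never broken afterwards.

Key step: step 6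

Assumption: step 5 is written for the ligand antipode that directs addition to the Si face of 11. Both antipodes derive from resolved NOBIN, and the right one is confirmed on the first run by correlating desilylated 13 with the alcohol from the (R)-BINAP–Ru reduction in the fallback to step 5.

Step 1
Reactants: 1 1,2,3,4-tetramethoxybenzene
Product: 4 2,3,4,5-tetramethoxyphenol, via aryllithium 2 (not isolated), via dimethyl arylboronate 3 (not isolated)
Conditions: n-BuLi, TMEDA, THF, 0 °C → rt; B(OMe)3, −78 °C → rt; 30 % H2O2, AcOH, 0 °C → rt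
Reagents that add atoms: hydrogen peroxide, OO
Why: Directed ortho-metalation next to OMe (the two ring C–H positions are equivalent), borylation and oxidative C→O migration form a standard arene-to-phenol sequence.

Step 2
Reactants: 4 2,3,4,5-tetramethoxyphenol
Product: 5 2-bromo-3,4,5,6-tetramethoxyphenol
Conditions: NBS (1.0 equiv), MeCN, −20 → 0 °C, dark
Reagents that add atoms: N-bromosuccinimide, O=C1CCC(=O)N1Br
Why: Electrophilic aromatic bromination can only take the single free ring position, which lies ortho to the activating OH; anhydrous, cold conditions hold back oxidation to the quinone.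

Step 3
Reactants: 5 2-bromo-3,4,5,6-tetramethoxyphenol
Product: 9 2,3,4,5-tetramethoxy-6-(trimethylsilyl)phenyl triflate, via aryl silyl ether 6 (not isolated), via lithiated silyl ether 7 (not isolated), via lithium silylphenolate 8 (not isolated)
Conditions: HMDS, THF, reflux, then evaporation; n-BuLi, THF, −78 °C; Tf2O, −78 °C → rt
Reagents that add atoms: hexamethyldisilazane, C[Si](C)(C)N[Si](C)(C)C; triflic anhydride, O=S(=O)(OS(=O)(=O)C(F)(F)F)C(F)(F)F
Why: O-silylation, Br/Li exchange, anionic 1,3-O→C silyl shift (retro-Brook rearrangement) and O-triflation are the standard one-pot entry to o-silylaryl triflates from o-bromophenols.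

Step 4
Reactants: 10 2-hydroxy-6-methoxybenzaldehyde
Product: 11 2-(benzyloxy)-6-methoxybenzaldehyde
Conditions: BnBr, K2CO3, DMF, 50 °C
Reagents that add atoms: benzyl bromide, BrCc1ccccc1
Why: Williamson ether synthesis caps the ring-B phenol, which would otherwise compete for the aryne in step 6, with a group that leaves under neutral conditions.

Step 5
Reactants: 11 2-(benzyloxy)-6-methoxybenzaldehyde; 12 1-methoxy-1-(trimethylsilyloxy)ethene
Product: 13 methyl (S)-3-[2-(benzyloxy)-6-methoxyphenyl]-3-(trimethylsilyloxy)propanoate
Conditions: Ti(Oi-Pr)4, tridentate Schiff base of NOBIN and 3-bromo-5-tert-butylsalicylaldehyde (Si-selective antipode), 3,5-di-tert-butylsalicylic acid (5 mol % each), Et2O, −10 °C → rt; filtration through Et3N-deactivated silica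
Reagents that add atoms: none
Why: In this catalytic enantioselective Mukaiyama acetate aldol addition the aldehyde binds to the chiral Ti(IV) complex, whose binaphthyl wall blocks the Re face, so C3 adds to the Si face and sets C2 as (S), and salicylate-assisted silyl transfer delivers the product directly as the TMS ether needed in step 6.

Step 6
Reactants: 9 2,3,4,5-tetramethoxy-6-(trimethylsilyl)phenyl triflate; 13 methyl (S)-3-[2-(benzyloxy)-6-methoxyphenyl]-3-(trimethylsilyloxy)propanoate
Product: 18 (S)-2-[2-(benzyloxy)-6-methoxyphenyl]-5,6,7,8-tetramethoxychroman-4-one, via tetramethoxybenzyne 14 (not isolated), via potassium alkoxide 15 (not isolated), via arylpotassium adduct 16 (not isolated), via tetrahedral alkoxide 17 (not isolated)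
Conditions: KF, 18-crown-6 (3 equiv each), 4 Å MS, THF, −20 → 0 °C, 9 (1.5 equiv) added slowly
Reagents that add atoms: none
Why: Proposed new method: fluoride removes the O-silyl group of 13 and the C-silyl group of 9, so that alkoxide 15 and aryne 14 meet in a medium free of O–H acids; 15 adds to one aryne carbon (bond O1–C8a), the ortho aryl anion 16 attacks the ester carbon C4 (bond C4–C4a) and tetrahedral alkoxide 17 expels methoxide, which is taken up by a further silyl group and so carries the process on instead of building up as base. The closest known reaction types are the annulation of arynes by methyl salicylates to xanthones (O-addition, then acyl capture), the insertion of arynes into the N–C(=O) bond of NH-β-lactams to 2,3-dihydroquinolin-4-ones and the O-arylation of aliphatic alcohols by arynes from o-silylaryl triflates; new is an aliphatic, silyl-masked β-hydroxy ester as the O/C(=O) partner and a chroman-4-one as the product. Ring C closes by a 6-exo-trig addition–elimination of the aryl anion at the ester carbonyl, after the intermolecular C–O bond has tied the two halves together. No new stereocentre arises in 18 (the hemiketal centre of 17 is lost again), and C2 keeps the (S) configuration from step 5 because its C–O and C–H bonds take no part. Regioselectivity, the usual weak point of 3-alkoxyarynes, is not required, since 14 is C2v-symmetric and both orientations give the same 18. Acyl capture has to outrun protonation of 16, retro-aldol cleavage of 15 and retro-oxa-Michael opening of 18; the proton-free alkoxide source, the six-membered transition state, the benzyl cap on the ring-B phenol and the low temperature are meant to secure this.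

Step 7
Reactants: 18 (S)-2-[2-(benzyloxy)-6-methoxyphenyl]-5,6,7,8-tetramethoxychroman-4-one
Product: 20 (S)-2-[2-(benzyloxy)-6-methoxyphenyl]-5-hydroxy-6,7,8-trimethoxychroman-4-one, via dichloroboron chelate 19 (not isolated)
Conditions: BCl3 (1.2 equiv), CH2Cl2, −78 → −30 °C; then H2O, 0 °C
Reagents that add atoms: none
Why: In this chelation-controlled aryl methyl ether cleavage (the standard 5-O-demethylation of polymethoxyflavonoids) BCl3 is held between C4=O and the peri O-5 in a six-membered chelate, so chloride should remove only that methyl group at a temperature at which the benzyl ether and the C2–O1 bond should hold.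

Step 8
Reactants: 20 (S)-2-[2-(benzyloxy)-6-methoxyphenyl]-5-hydroxy-6,7,8-trimethoxychroman-4-one
Product: 21 (S)-5-hydroxy-2-(2-hydroxy-6-methoxyphenyl)-6,7,8-trimethoxychroman-4-one
Conditions: H2 (1 atm), 10 % Pd/C, EtOAc, rt
Reagents that add atoms: none
Why: Catalytic hydrogenolysis of the primary aryl benzyl ether is faster than that of the hindered cyclic C2–O1 bond and runs under neutral conditions, which avoids acid- or base-induced ring opening to the chalcone and so keeps C2 intact.

**Compound list**
1 | 1,2,3,4-tetramethoxybenzene | COc1ccc(OC)c(OC)c1OC | starting material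
2 | (2,3,4,5-tetramethoxyphenyl)lithium | COc1cc([Li])c(OC)c(OC)c1OC | intermediate
3 | dimethyl (2,3,4,5-tetramethoxyphenyl)boronate | COB(OC)c1cc(OC)c(OC)c(OC)c1OC | intermediate
4 | 2,3,4,5-tetramethoxyphenol | COc1cc(O)c(OC)c(OC)c1OC | intermediate
5 | 2-bromo-3,4,5,6-tetramethoxyphenol | COc1c(O)c(Br)c(OC)c(OC)c1OC | intermediate
6 | (2-bromo-3,4,5,6-tetramethoxyphenoxy)trimethylsilane | COc1c(O[Si](C)(C)C)c(Br)c(OC)c(OC)c1OC | intermediate
7 | [2,3,4,5-tetramethoxy-6-(trimethylsilyloxy)phenyl]lithium | COc1c(O[Si](C)(C)C)c([Li])c(OC)c(OC)c1OC | intermediate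
8 | lithium 2,3,4,5-tetramethoxy-6-(trimethylsilyl)phenolate | COc1c([O-])c([Si](C)(C)C)c(OC)c(OC)c1OC.[Li+] | intermediate
9 | 2,3,4,5-tetramethoxy-6-(trimethylsilyl)phenyl trifluoromethanesulfonate | COc1c(OS(=O)(=O)C(F)(F)F)c([Si](C)(C)C)c(OC)c(OC)c1OC | intermediate
10 | 2-hydroxy-6-methoxybenzaldehyde | COc1cccc(O)c1C=O | starting material
11 | 2-(benzyloxy)-6-methoxybenzaldehyde | COc1cccc(OCc2ccccc2)c1C=O | intermediate
12 | 1-methoxy-1-(trimethylsilyloxy)ethene | C=C(OC)O[Si](C)(C)C | starting material
13 | methyl (S)-3-[2-(benzyloxy)-6-methoxyphenyl]-3-(trimethylsilyloxy)propanoate | COc1cccc(OCc2ccccc2)c1[C@@H](O[Si](C)(C)C)CC(=O)OC | intermediate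
14 | 3,4,5,6-tetramethoxybenzyne | COC1=C(OC)C(OC)=C(OC)C#C1 | intermediate
15 | potassium (S)-1-[2-(benzyloxy)-6-methoxyphenyl]-3-methoxy-3-oxopropan-1-olate | COc1cccc(OCc2ccccc2)c1[C@@H]([O-])CC(=O)OC.[K+] | intermediate
16 | methyl (S)-3-[2-(benzyloxy)-6-methoxyphenyl]-3-(2-potassio-3,4,5,6-tetramethoxyphenoxy)propanoate | COc1cccc(OCc2ccccc2)c1[C@@H](Oc1c([K])c(OC)c(OC)c(OC)c1OC)CC(=O)OC | intermediate
17 | potassium (2S)-2-[2-(benzyloxy)-6-methoxyphenyl]-4,5,6,7,8-pentamethoxychroman-4-olate (C4 undefined) | COc1cccc(OCc2ccccc2)c1[C@@H]1CC([O-])(OC)c2c(OC)c(OC)c(OC)c(OC)c2O1.[K+] | intermediate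
18 | (S)-2-[2-(benzyloxy)-6-methoxyphenyl]-5,6,7,8-tetramethoxychroman-4-one | COc1cccc(OCc2ccccc2)c1[C@@H]1CC(=O)c2c(OC)c(OC)c(OC)c(OC)c2O1 | intermediate
19 | (S)-2-[2-(benzyloxy)-6-methoxyphenyl]-5-(dichloroboryloxy)-6,7,8-trimethoxychroman-4-one (B chelated by C4=O) | COc1cccc(OCc2ccccc2)c1[C@@H]1CC(=O)c2c(OB(Cl)Cl)c(OC)c(OC)c(OC)c2O1 | intermediate
20 | (S)-2-[2-(benzyloxy)-6-methoxyphenyl]-5-hydroxy-6,7,8-trimethoxychroman-4-one | COc1cccc(OCc2ccccc2)c1[C@@H]1CC(=O)c2c(O)c(OC)c(OC)c(OC)c2O1 | intermediate
21 | (S)-5-hydroxy-2-(2-hydroxy-6-methoxyphenyl)-6,7,8-trimethoxychroman-4-one | COc1cccc(O)c1[C@@H]1CC(=O)c2c(O)c(OC)c(OC)c(OC)c2O1 | target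

Total step count: 8. Longest linear sequence: 6 (steps 1, 2, 3, 6, 7, 8).

**Steps most likely to fail**

Step 6.
- The hindered secondary alkoxide may add only slowly to an aryne carbon flanked by OMe.
- The free alkoxide may undergo retro-aldol cleavage, with erosion of enantiopurity.
- The aryl anion may take a proton from the α-CH2 group, followed by β-elimination of the aryloxide.
- The basic medium may open the product by retro-oxa-Michael reaction.

The fallback sets out from 4 and 11, returns at 18 and uses only classical flavanone chemistry. Phenol 4 is C-acetylated at its only free ring position (AcOH, BF3·OEt2, 70 °C, Friedel–Crafts acylation of the Fries type) to 2'-hydroxy-3',4',5',6'-tetramethoxyacetophenone F1. Claisen–Schmidt condensation with 11 (KOH, EtOH, rt) should give the (E)-2'-hydroxychalcone F2. Intramolecular oxa-Michael addition (NaOAc, EtOH, reflux), which the 6'-methoxy group favours, should give the racemic flavanone F3. Preparative HPLC on a polysaccharide chiral stationary phase then separates this into 18 and its antipode.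

Step 7.
- The Lewis acid may ionise the C2–O1 bond, whose benzylic carbon carries two ortho oxygen donors, leading to racemisation or opening to the chalcone.
- The benzyl group may be lost prematurely.
- A second demethylation may occur at O-6.

The fallback sets out from 18, returns at 20 and replaces Lewis acid cleavage by a redox detour. Oxidative demethylation of the para-related O-5/O-8 pair (CAN, MeCN/H2O, 0 °C) should give the flavanone-5,8-quinone F4. Reduction with Na2S2O4 (EtOAc/H2O) gives the 5,8-hydroquinone F5. The 8-OH is not tied to C4=O by a hydrogen bond as the 5-OH is, so it should be methylated selectively (TMSCHN2, i-Pr2NEt, MeCN/MeOH, 0 °C) to give 20.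

Step 5.
- Facial selectivity or turnover may be poor, because the two ortho alkoxy groups twist the formyl group out of plane and can chelate titanium.
- The labile TMS group may be lost on isolation.

The fallback sets out from 11, returns at 13 and moves the stereo-defining event from C–C bond formation to ketone reduction. The lithium enolate of methyl acetate (LDA, THF, −78 °C) adds to 11 to give the racemic β-hydroxy ester F6. Dess–Martin oxidation gives the β-keto ester F7. Noyori asymmetric hydrogenation (RuCl2[(R)-BINAP], H2, MeOH, 50 °C) should give the (S)-β-hydroxy ester F8. The facial sense is the one that gives (R)-3-hydroxybutanoate, which reads (S) for an aryl carbinol. TMSCl and imidazole in CH2Cl2 then give 13.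

Further compounds
F1 | step 6 | 2'-hydroxy-3',4',5',6'-tetramethoxyacetophenone | CC(=O)c1c(O)c(OC)c(OC)c(OC)c1OC
F2 | step 6 | (E)-3-[2-(benzyloxy)-6-methoxyphenyl]-1-(2-hydroxy-3,4,5,6-tetramethoxyphenyl)prop-2-en-1-one | COc1cccc(OCc2ccccc2)c1/C=C/C(=O)c1c(O)c(OC)c(OC)c(OC)c1OC
F3 | step 6 | racemic 2-[2-(benzyloxy)-6-methoxyphenyl]-5,6,7,8-tetramethoxychroman-4-one | COc1cccc(OCc2ccccc2)c1C1CC(=O)c2c(OC)c(OC)c(OC)c(OC)c2O1
F4 | step 7 | (S)-2-[2-(benzyloxy)-6-methoxyphenyl]-6,7-dimethoxy-2,3-dihydrochromene-4,5,8-trione | COc1cccc(OCc2ccccc2)c1[C@@H]1CC(=O)C2=C(O1)C(=O)C(OC)=C(OC)C2=O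
F5 | step 7 | (S)-2-[2-(benzyloxy)-6-methoxyphenyl]-5,8-dihydroxy-6,7-dimethoxychroman-4-one | COc1cccc(OCc2ccccc2)c1[C@@H]1CC(=O)c2c(O)c(OC)c(OC)c(O)c2O1
F6 | step 5 | racemic methyl 3-[2-(benzyloxy)-6-methoxyphenyl]-3-hydroxypropanoate | COc1cccc(OCc2ccccc2)c1C(O)CC(=O)OC
F7 | step 5 | methyl 3-[2-(benzyloxy)-6-methoxyphenyl]-3-oxopropanoate | COc1cccc(OCc2ccccc2)c1C(=O)CC(=O)OC
F8 | step 5 | methyl (S)-3-[2-(benzyloxy)-6-methoxyphenyl]-3-hydroxypropanoate | COc1cccc(OCc2ccccc2)c1[C@@H](O)CC(=O)OC
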